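**Retrosynthetic overview**

1. The (2S,4R)-ketone comes from Dess–Martin oxidation of the anti,anti bis-pyrone carbinol. The two α-stereocentres travel as a configurationally stable, silyl-protected stereotriad until the last step.
2. Both γ-pyrones come from C–O cyclodehydration of 1,3,5-triketones. Ring A (pentyl pyrone) is closed first, ring B (ethyl pyrone) second.
3. The triketones come from Claisen acylations at the two ends of a differentiated C5 core: the Weinreb amide end takes pentan-3-one, then methyl hexanoate (ring A); the acid end takes 4-methylheptane-3,5-dione (ring B).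
4. The differentiated core comes from an enantioselective C–N desymmetrisation of a meso glutaric anhydride with N,O-dimethylhydroxylamine. This is the new step and it fixes the absolute configuration.
5. The meso anhydride comes from a double anti-selective Fráter–Seebach methylation of dimethyl 3-hydroxyglutarate.

The sulfonamide catalyst is defined as the pseudo-enantiomer, quinidine- or quinine-derived, that is observed to direct the amine to the carbonyl next to the (R)-configured carbon of meso anhydride 6.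

**Route**

Step 1
Reactants: 1 dimethyl 3-hydroxypentanedioate
Product: 3 dimethyl (2R,3r,4S)-3-hydroxy-2,4-dimethylpentanedioate, via anti-monomethyl diester 2 (not isolated)
Conditions: LiN(i-Pr)2 (2.2 equiv), THF, −78 → −20 °C; MeI (1.1 equiv), DMPU, −78 → −20 °C; LiN(i-Pr)2 (1.2 equiv), −78 → −20 °C; MeI (1.5 equiv), → 0 °C; 1 M HCl
Reagents that add atoms: iodomethane, CI
Why: Fráter–Seebach alkylation, in which each lithium alkoxide–enolate chelate is methylated anti to the carbinol substituent, so running it on the two esters in turn gives the anti,anti (meso, 2R,4S) diester and fixes the relative configuration of the two future stereocentres.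

Step 2
Reactants: 3 dimethyl (2R,3r,4S)-3-hydroxy-2,4-dimethylpentanedioate
Product: 4 dimethyl (2R,3r,4S)-3-[(tert-butyldimethylsilyl)oxy]-2,4-dimethylpentanedioate
Conditions: t-BuMe2SiOTf (1.3 equiv), 2,6-lutidine (2 equiv), CH2Cl2, 0 °C → rt
Reagents that add atoms: tert-butyldimethylsilyl trifluoromethanesulfonate, CC(C)(C)[Si](C)(C)OS(=O)(=O)C(F)(F)F
Why: Silyl triflate silylation of a hindered secondary alcohol masks the future ketone carbon as a robust, non-acidic ether that keeps the flanking stereocentres non-enolisable in all later base steps.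

Step 3
Reactants: 4 dimethyl (2R,3r,4S)-3-[(tert-butyldimethylsilyl)oxy]-2,4-dimethylpentanedioate
Product: 6 (3R,4r,5S)-4-[(tert-butyldimethylsilyl)oxy]-3,5-dimethyloxane-2,6-dione, via silyloxy diacid 5 (not isolated)
Conditions: LiOH·H2O (6 equiv), THF/MeOH/H2O, 40 °C; 1 M HCl; crude diacid, Ac2O, 60 °C; crystallise from hexane
Reagents that add atoms: lithium hydroxide, [Li+].[OH-]
Why: Ester saponification followed by dehydrative cyclisation of the glutaric acid gives the six-membered anhydride, and the anti,anti isomer is the crystalline one, so any syn,anti material from step 1 is removed here.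

Step 4
Reactants: 6 (3R,4r,5S)-4-[(tert-butyldimethylsilyl)oxy]-3,5-dimethyloxane-2,6-dione, 7 N,O-dimethylhydroxylamine
Product: 8 (2S,3S,4R)-3-[(tert-butyldimethylsilyl)oxy]-5-[methoxy(methyl)amino]-2,4-dimethyl-5-oxopentanoic acid
Conditions: 7 (1.15 equiv, syringe pump, 6 h), 3,5-bis(trifluoromethyl)benzenesulfonamide of 9-amino-9-deoxy-9-epi-quinidine or -quinine (C28H27F6N3O3S, 10 mol %, pseudo-enantiomer giving the (2S,3S,4R)-acid), MTBE (0.02 M), −40 °C; 1 M HCl wash
Reagents that add atoms: none
Why: Proposed new method: a catalytic enantioselective desymmetrising aminolysis of a meso anhydride that delivers a Weinreb amide directly — the sulfonamide N–H binds one enantiotopic carbonyl while the quinuclidine nitrogen removes the N–H proton of the weakly basic α-nucleophile MeNHOMe (pKaH about 4.8) in the rate-limiting step, and low temperature, high dilution and slow addition hold down the uncatalysed aminolysis that defeats ordinary amines; the closest known reaction type is the cinchona sulfonamide- or thiourea-catalysed alcoholysis and thiolysis of meso anhydrides (to my knowledge the hydroxylamine version has not been described); by choosing which carbonyl becomes the ring A acyl donor this step sets the absolute configuration of both stereocentres.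

Step 5
Reactants: 8 (2S,3S,4R)-3-[(tert-butyldimethylsilyl)oxy]-5-[methoxy(methyl)amino]-2,4-dimethyl-5-oxopentanoic acid, 9 pentan-3-one
Product: 10 (2S,3S,4R)-3-[(tert-butyldimethylsilyl)oxy]-2,4,6-trimethyl-5,7-dioxononanoic acid
Conditions: 9 (3.3 equiv), LiN(i-Pr)2 (3.3 equiv), THF, −78 °C; add 8; −78 → 0 °C; cold 1 M HCl
Reagents that add atoms: none
Why: Claisen-type acylation of a ketone lithium enolate by a Weinreb amide stops at the chelated tetrahedral adduct and gives the 1,3-diketone on quench, while the lithium carboxylate end is inert and neither stereocentre is deprotonated by the enolate.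

Step 6
Reactants: 10 (2S,3S,4R)-3-[(tert-butyldimethylsilyl)oxy]-2,4,6-trimethyl-5,7-dioxononanoic acid, 11 methyl hexanoate
Product: 13 (2S,3S,4R)-3-[(tert-butyldimethylsilyl)oxy]-4-(3,5-dimethyl-4-oxo-6-pentyl-4H-pyran-2-yl)-2-methylpentanoic acid, via triketone acid 12 (not isolated)
Conditions: LiN(i-Pr)2 (3.1 equiv), THF, −78 → −20 °C; 11 (1.5 equiv), −20 → 0 °C; cold 1 M HCl; crude triketone, p-toluenesulfonic acid monohydrate (TsOH·H2O, 20 mol %), toluene, molecular sieves, 60 °C
Reagents that add atoms: none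
Why: Hauser–Harris terminal acylation of the β-diketone polyanion (kinetic deprotonation at the ethyl CH2, not at the hindered core CH) gives the 1,3,5-triketone, and its acid-catalysed cyclodehydration forms the C–O bond that closes ring A without touching the stereocentre, because the triketone enolises between its carbonyls.

Step 7
Reactants: 13 (2S,3S,4R)-3-[(tert-butyldimethylsilyl)oxy]-4-(3,5-dimethyl-4-oxo-6-pentyl-4H-pyran-2-yl)-2-methylpentanoic acid, 14 4-methylheptane-3,5-dione
Product: 16 2-[(2R,3S,4S)-3-[(tert-butyldimethylsilyl)oxy]-4,6,8-trimethyl-5,7,9-trioxoundecan-2-yl]-3,5-dimethyl-6-pentyl-4H-pyran-4-one, via acyl imidazole 15 (not isolated)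
Conditions: 1,1′-carbonyldiimidazole (CDI, 1.1 equiv), THF, rt; cannulate into dianion from 14 (3.6 equiv) and LiN(i-Pr)2 (7.2 equiv), THF, −78 °C, 30 min; AcOH at −78 °C
Reagents that add atoms: none
Why: Hauser–Harris C-acylation of the terminal carbanion of the symmetric diketone dianion by an acyl imidazole is fast at −78 °C, faster than proton transfer from the pyrone side chains, and the symmetry of 14 removes any regiochemical question.

Step 8
Reactants: 16 2-[(2R,3S,4S)-3-[(tert-butyldimethylsilyl)oxy]-4,6,8-trimethyl-5,7,9-trioxoundecan-2-yl]-3,5-dimethyl-6-pentyl-4H-pyran-4-one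
Product: 18 2-[(2R,3R,4S)-4-(6-ethyl-3,5-dimethyl-4-oxo-4H-pyran-2-yl)-3-hydroxypentan-2-yl]-3,5-dimethyl-6-pentyl-4H-pyran-4-one, via bis-pyrone silyl ether 17 (not isolated)
Conditions: p-toluenesulfonic acid monohydrate (TsOH·H2O, 20 mol %), toluene, molecular sieves, 60 °C; then MeCN, 48% aq. HF, rt; aq. NaHCO3
Reagents that add atoms: none
Why: Acid-catalysed cyclodehydration of the second 1,3,5-triketone forms the C–O bond of ring B, and acidic fluoride desilylation then frees the carbinol without any base that could trigger β-elimination or epimerisation next to the pyrones.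

Step 9
Reactants: 18 2-[(2R,3R,4S)-4-(6-ethyl-3,5-dimethyl-4-oxo-4H-pyran-2-yl)-3-hydroxypentan-2-yl]-3,5-dimethyl-6-pentyl-4H-pyran-4-one
Product: 19 (2S,4R)-2-(3,5-dimethyl-4-oxo-6-pentyl-4H-pyran-2-yl)-4-(6-ethyl-3,5-dimethyl-4-oxo-4H-pyran-2-yl)pentan-3-one
Conditions: Dess–Martin periodinane (1.5 equiv), NaHCO3 (5 equiv), CH2Cl2, 0 °C → rt, 1 h; filter through neutral silica, chromatograph cold
Reagents that add atoms: none
Why: Dess–Martin oxidation of the secondary carbinol under buffered, near-neutral conditions gives the ketone without a base able to enolise the two now-labile α-stereocentres, whose relative configuration came from step 1 and absolute configuration from step 4.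

**Compound list**

1 | dimethyl 3-hydroxypentanedioate | COC(=O)CC(O)CC(=O)OC | starting material
2 | rac-dimethyl (2R,3R)-3-hydroxy-2-methylpentanedioate (anti; lithium alkoxide in the flask; one enantiomer drawn) | COC(=O)[C@H](C)[C@H](O)CC(=O)OC | intermediate (not isolated)
3 | dimethyl (2R,3r,4S)-3-hydroxy-2,4-dimethylpentanedioate (meso, anti,anti) | COC(=O)[C@H](C)[C@H](O)[C@H](C)C(=O)OC | intermediate
4 | dimethyl (2R,3r,4S)-3-[(tert-butyldimethylsilyl)oxy]-2,4-dimethylpentanedioate | COC(=O)[C@H](C)[C@H](O[Si](C)(C)C(C)(C)C)[C@H](C)C(=O)OC | intermediate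
5 | (2R,3r,4S)-3-[(tert-butyldimethylsilyl)oxy]-2,4-dimethylpentanedioic acid | OC(=O)[C@H](C)[C@H](O[Si](C)(C)C(C)(C)C)[C@H](C)C(=O)O | intermediate (not isolated)
6 | (3R,4r,5S)-4-[(tert-butyldimethylsilyl)oxy]-3,5-dimethyloxane-2,6-dione (meso anhydride) | O=C1[C@H](C)[C@H](O[Si](C)(C)C(C)(C)C)[C@H](C)C(=O)O1 | intermediate
7 | N,O-dimethylhydroxylamine (free base) | CNOC | starting material
8 | (2S,3S,4R)-3-[(tert-butyldimethylsilyl)oxy]-5-[methoxy(methyl)amino]-2,4-dimethyl-5-oxopentanoic acid | CON(C)C(=O)[C@H](C)[C@H](O[Si](C)(C)C(C)(C)C)[C@H](C)C(=O)O | intermediate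
9 | pentan-3-one | CCC(=O)CC | starting material
10 | (2S,3S,4R)-3-[(tert-butyldimethylsilyl)oxy]-2,4,6-trimethyl-5,7-dioxononanoic acid (C6 epimers and enol forms) | CCC(=O)C(C)C(=O)[C@H](C)[C@H](O[Si](C)(C)C(C)(C)C)[C@H](C)C(=O)O | intermediate
11 | methyl hexanoate | CCCCCC(=O)OC | starting material
12 | (2S,3S,4R)-3-[(tert-butyldimethylsilyl)oxy]-2,4,6,8-tetramethyl-5,7,9-trioxotetradecanoic acid (C6, C8 epimers and enol forms) | CCCCCC(=O)C(C)C(=O)C(C)C(=O)[C@H](C)[C@H](O[Si](C)(C)C(C)(C)C)[C@H](C)C(=O)O | intermediate (not isolated)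
13 | (2S,3S,4R)-3-[(tert-butyldimethylsilyl)oxy]-4-(3,5-dimethyl-4-oxo-6-pentyl-4H-pyran-2-yl)-2-methylpentanoic acid | CCCCCc1oc([C@H](C)[C@H](O[Si](C)(C)C(C)(C)C)[C@H](C)C(=O)O)c(C)c(=O)c1C | intermediate
14 | 4-methylheptane-3,5-dione | CCC(=O)C(C)C(=O)CC | starting material
15 | 1-[(2S,3S,4R)-3-[(tert-butyldimethylsilyl)oxy]-4-(3,5-dimethyl-4-oxo-6-pentyl-4H-pyran-2-yl)-2-methylpentanoyl]-1H-imidazole | CCCCCc1oc([C@H](C)[C@H](O[Si](C)(C)C(C)(C)C)[C@H](C)C(=O)n2ccnc2)c(C)c(=O)c1C | intermediate (not isolated)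
16 | 2-[(2R,3S,4S)-3-[(tert-butyldimethylsilyl)oxy]-4,6,8-trimethyl-5,7,9-trioxoundecan-2-yl]-3,5-dimethyl-6-pentyl-4H-pyran-4-one (C6, C8 epimers and enol forms) | CCCCCc1oc([C@H](C)[C@H](O[Si](C)(C)C(C)(C)C)[C@H](C)C(=O)C(C)C(=O)C(C)C(=O)CC)c(C)c(=O)c1C | intermediate
17 | 2-[(2R,3R,4S)-3-[(tert-butyldimethylsilyl)oxy]-4-(6-ethyl-3,5-dimethyl-4-oxo-4H-pyran-2-yl)pentan-2-yl]-3,5-dimethyl-6-pentyl-4H-pyran-4-one | CCCCCc1oc([C@H](C)[C@H](O[Si](C)(C)C(C)(C)C)[C@H](C)c2oc(CC)c(C)c(=O)c2C)c(C)c(=O)c1C | intermediate (not isolated)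
18 | 2-[(2R,3R,4S)-4-(6-ethyl-3,5-dimethyl-4-oxo-4H-pyran-2-yl)-3-hydroxypentan-2-yl]-3,5-dimethyl-6-pentyl-4H-pyran-4-one | CCCCCc1oc([C@H](C)[C@H](O)[C@H](C)c2oc(CC)c(C)c(=O)c2C)c(C)c(=O)c1C | intermediate
19 | (2S,4R)-2-(3,5-dimethyl-4-oxo-6-pentyl-4H-pyran-2-yl)-4-(6-ethyl-3,5-dimethyl-4-oxo-4H-pyran-2-yl)pentan-3-one | CCCCCc1oc([C@H](C)C(=O)[C@H](C)c2oc(CC)c(C)c(=O)c2C)c(C)c(=O)c1C | target

**Step count and risks**

Total step count: 9. Longest linear sequence: 9 (1 → 19); compounds 7, 9, 11 and 14 are purchased.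

The three steps most likely to fail:

Step 4 (the new desymmetrising aminolysis). The risks are a racemic background aminolysis and a level of induction that cannot be read from precedent. The fallback uses known chemistry and sets out from 6. Alkaloid-mediated alcoholysis (quinidine or its pseudo-enantiomer quinine, whichever places the ester next to the (S)-carbon; benzyl alcohol, toluene, −55 °C) gives (2R,3S,4S)-5-(benzyloxy)-3-[(tert-butyldimethylsilyl)oxy]-2,4-dimethyl-5-oxopentanoic acid F1. Amide coupling of its free acid with N,O-dimethylhydroxylamine hydrochloride (EDC·HCl, HOBt, i-Pr2NEt, CH2Cl2) gives benzyl (2S,3S,4R)-3-[(tert-butyldimethylsilyl)oxy]-5-[methoxy(methyl)amino]-2,4-dimethyl-5-oxopentanoate F2. Hydrogenolysis (H2, palladium on carbon, EtOAc) frees the acid and comes back to the route at 8, at the cost of two extra steps.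

Step 6 (polyanion acylation with an enolisable ester, then cyclisation beside a free acid). The risks are proton transfer from methyl hexanoate, slow acylation that forces warming, and deprotonation next to the carboxylate. The fallback sets out from 10 and replaces the ester Claisen by aldol and oxidation. The same polyanion (LiN(i-Pr)2, THF, −78 °C) adds to hexanal within minutes at −78 °C to give (2S,3S,4R)-3-[(tert-butyldimethylsilyl)oxy]-9-hydroxy-2,4,6,8-tetramethyl-5,7-dioxotetradecanoic acid F3 as a mixture at C6, C8 and C9. Dess–Martin (or Swern) oxidation of the crude carbinol comes back to the route at triketone acid 12, which is cyclised to 13 as in step 6.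

Step 7 (strongly basic dianion in the presence of ring A and a β-silyloxy acyl donor). The risks are deprotonation of the pyrone side chain with loss of silanolate, and enolisation of the acyl imidazole. The fallback sets out from 13 and uses a non-basic Mukaiyama–Claisen coupling. Acid 13 is converted with 1-chloro-N,N,2-trimethylprop-1-en-1-amine (CH2Cl2, 0 °C) into (2S,3S,4R)-3-[(tert-butyldimethylsilyl)oxy]-4-(3,5-dimethyl-4-oxo-6-pentyl-4H-pyran-2-yl)-2-methylpentanoyl chloride F4. Diketone 14 is silylated twice: Me3SiCl/Et3N gives 4-methyl-5-[(trimethylsilyl)oxy]hept-4-en-3-one F5, then LiN(i-Pr)2/Me3SiCl gives 4-methyl-3,5-bis[(trimethylsilyl)oxy]hepta-2,4-diene F6. The diene terminus of F6 is acylated by F4 (CH2Cl2, −78 → 20 °C), and aqueous work-up comes back to the route at triketone 16.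

**Further compounds**

F1 | step 4 | (2R,3S,4S)-5-(benzyloxy)-3-[(tert-butyldimethylsilyl)oxy]-2,4-dimethyl-5-oxopentanoic acid | OC(=O)[C@H](C)[C@H](O[Si](C)(C)C(C)(C)C)[C@H](C)C(=O)OCc1ccccc1
F2 | step 4 | benzyl (2S,3S,4R)-3-[(tert-butyldimethylsilyl)oxy]-5-[methoxy(methyl)amino]-2,4-dimethyl-5-oxopentanoate | CON(C)C(=O)[C@H](C)[C@H](O[Si](C)(C)C(C)(C)C)[C@H](C)C(=O)OCc1ccccc1
F3 | step 6 | (2S,3S,4R)-3-[(tert-butyldimethylsilyl)oxy]-9-hydroxy-2,4,6,8-tetramethyl-5,7-dioxotetradecanoic acid | CCCCCC(O)C(C)C(=O)C(C)C(=O)[C@H](C)[C@H](O[Si](C)(C)C(C)(C)C)[C@H](C)C(=O)O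
F4 | step 7 | (2S,3S,4R)-3-[(tert-butyldimethylsilyl)oxy]-4-(3,5-dimethyl-4-oxo-6-pentyl-4H-pyran-2-yl)-2-methylpentanoyl chloride | CCCCCc1oc([C@H](C)[C@H](O[Si](C)(C)C(C)(C)C)[C@H](C)C(Cl)=O)c(C)c(=O)c1C
F5 | step 7 | 4-methyl-5-[(trimethylsilyl)oxy]hept-4-en-3-one | CCC(=O)C(C)=C(CC)O[Si](C)(C)C
F6 | step 7 | 4-methyl-3,5-bis[(trimethylsilyl)oxy]hepta-2,4-diene | CC=C(O[Si](C)(C)C)C(C)=C(CC)O[Si](C)(C)C
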